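The oxolane is numbered O1, C2 (guaiacyl), C3 (CH2OH = C9), C4 (syringoyl), C5. The chain O1–C5–C4–C3–C9–OH is read as cis-but-2-ene-1,4-diol, and C2 as the carbonyl carbon of vanillin. The oxolane is then the ring-contracted isomer of a seven-membered cyclic vinyl acetal. The key step is a Lewis-acid-triggered [1,3] O-to-C shift of an enantioenriched 2-aryl-5-(1-arylvinyl)-4,5-dihydro-1,3-dioxepine. It forms C2–C3, closes the oxolane, unveils C9 as an aldehyde, and sets C2 and C3 from the single C4 centre. That centre comes from a desymmetrising asymmetric Heck reaction. The arylvinyl group is the latent syringoyl ketone. The classical lactone-aldol/etherification route instead delivers the 3,4-cis series and must epimerise C4.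

Key step: step 5

Remark on locants: plain locants refer to the oxolane of the target, and dioxepine locants carry the suffix d. The mapping is C2d→C2, O3d→O1, C4d→C5, C5d→C4, C6d→C3, C7d→C9, O1d→oxygen on C9.
Assumption 1: the sense of induction of (S)-t-Bu-PHOX in step 4 is assigned by analogy; should it prove opposite, (R)-t-Bu-PHOX is used and nothing else changes.
Assumption 2: 8 should form as a mixture of epimers at the acetal carbon C2d; this centre is left undefined in its SMILES because step 5 erases it.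

Step 1
Reactants: 1 4-(benzyloxy)-3-methoxybenzaldehyde (O-benzylvanillin); 2 (Z)-but-2-ene-1,4-diol
Product: 3 2-[4-(benzyloxy)-3-methoxyphenyl]-4,7-dihydro-1,3-dioxepine
Conditions: p-TsOH·H2O (cat.), toluene, Dean–Stark, reflux
Reagents that add atoms: none
Why: Acid-catalysed acetalisation with azeotropic removal of water, in which the cis geometry of the diol favours closure of the seven-membered ring, and the product has a mirror plane through C2d, so no stereocentre arises.

Step 2
Reactants: 4 1-(4-hydroxy-3,5-dimethoxyphenyl)ethan-1-one (acetosyringone)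
Product: 5 1-[4-(benzyloxy)-3,5-dimethoxyphenyl]ethan-1-one
Conditions: BnBr, K2CO3, DMF, 60 °C
Reagents that add atoms: benzyl bromide, BrCc1ccccc1
Why: Williamson ether synthesis on the acidic para-acyl phenol, which masks the oxidation-prone syringyl phenol until the last step.

Step 3
Reactants: 5 1-[4-(benzyloxy)-3,5-dimethoxyphenyl]ethan-1-one
Product: 7 1-[4-(benzyloxy)-3,5-dimethoxyphenyl]ethenyl trifluoromethanesulfonate, via potassium enolate 6 (not isolated)
Conditions: KHMDS, THF, −78 °C; then PhNTf2, −78 °C → 0 °C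
Reagents that add atoms: N-phenylbis(trifluoromethanesulfonimide), O=S(=O)(N(c1ccccc1)S(=O)(=O)C(F)(F)F)C(F)(F)F; potassium hexamethyldisilazide, C[Si](C)(C)[N-][Si](C)(C)C.[K+] (potassium only in 6)
Why: Deprotonation of a methyl ketone with a single enolisable side followed by O-sulfonylation with a mild triflyl donor is the standard enol triflate synthesis, and it gives the alkenyl electrophile that carries C7' and the syringyl ring.

Step 4
Reactants: 3 2-[4-(benzyloxy)-3-methoxyphenyl]-4,7-dihydro-1,3-dioxepine (excess, recoverable); 7 1-[4-(benzyloxy)-3,5-dimethoxyphenyl]ethenyl trifluoromethanesulfonate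
Product: 8 (5R)-2-[4-(benzyloxy)-3-methoxyphenyl]-5-{1-[4-(benzyloxy)-3,5-dimethoxyphenyl]ethenyl}-4,5-dihydro-1,3-dioxepine (both C2d epimers)
Conditions: Pd2(dba)3 (3 mol %), (S)-t-Bu-PHOX (7 mol %), i-Pr2NEt, THF, 70 °C
Reagents that add atoms: none
Why: In this intermolecular asymmetric Heck reaction (cationic triflate manifold) the P,N-ligated alkenylpalladium cation distinguishes the two enantiotopic alkene carbons of achiral 3 during syn-carbopalladation, and because the hydrogen on the newly substituted carbon is anti to palladium, syn β-hydride elimination can only run towards the O–CH2 group and should deliver the vinyl acetal with the (5R) centre, the future C4.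

Step 5
Reactants: 8 (5R)-2-[4-(benzyloxy)-3-methoxyphenyl]-5-{1-[4-(benzyloxy)-3,5-dimethoxyphenyl]ethenyl}-4,5-dihydro-1,3-dioxepine
Product: 10 (2S,3S,4R)-2-[4-(benzyloxy)-3-methoxyphenyl]-4-{1-[4-(benzyloxy)-3,5-dimethoxyphenyl]ethenyl}oxolane-3-carbaldehyde (all-trans), via oxocarbenium silyl enol ether ion pair 9 (not isolated)
Conditions: TMSOTf (20 mol %), 2,6-di-tert-butyl-4-methylpyridine (10 mol %), CH2Cl2, −78 °C → 0 °C; then aq. NaHCO3
Reagents that add atoms: trimethylsilyl trifluoromethanesulfonate, C[Si](C)(C)OS(=O)(=O)C(F)(F)F (atoms present only in 9, released again on closure)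
Why: TMSOTf silylates the enol-ether oxygen O1d, and the C2d–O1d bond ionises in preference to C2d–O3d because an enolate is the better leaving group and the 4-benzyloxy-3-methoxyphenyl group stabilises the (E)-oxocarbenium ion, which stays tethered through O3d–C4d–C5d to the (Z)-silyl enol ether it has released (ion pair 9, the same from both C2d epimers of 8). The enol carbon C6d then adds to the oxocarbenium carbon in an intramolecular Mukaiyama-aldol-type step and TMSOTf is returned, which is the known Lewis-acid-mediated [1,3] O-to-C rearrangement (ring contraction) of 4,5-dihydro-1,3-dioxepines to oxolane-3-carbaldehydes, a relative of the Petasis–Ferrier rearrangement. The oxolane closes in a 5-(enol-exo)-endo-trig mode, formally 5-endo at C=O+ but routine for oxocarbenium and iminium ions (Prins–pinacol, aza-Cope/Mannich). C3 is set by the Heck-derived centre: A(1,3) strain in the (Z)-enol ether holds the C5d–H bond in the enol plane, the tether and the arylvinyl group then lie on opposite faces, and bond formation on the tether face puts the formyl group trans to the arylvinyl group. C2 is set by the (E)-geometry of the cation and, because closure is reversible with so electron-rich an aryl group, by equilibration through 9 on warming to the all-trans oxolane, whereas C4 is neither enolisable nor ionisable and keeps its configuration. The step needs chemoselectivity for the silyl enol ether over the 1,1-disubstituted styrene, secured by the far higher nucleophilicity of the former and by 5-ring versus 6-endo Prins closure, and it needs the absence of protic acid, secured by the hindered pyridine, so that the styrene double bond cannot migrate into C4.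

Step 6
Reactants: 10 (2S,3S,4R)-2-[4-(benzyloxy)-3-methoxyphenyl]-4-{1-[4-(benzyloxy)-3,5-dimethoxyphenyl]ethenyl}oxolane-3-carbaldehyde
Product: 11 [(2S,3R,4R)-2-[4-(benzyloxy)-3-methoxyphenyl]-4-{1-[4-(benzyloxy)-3,5-dimethoxyphenyl]ethenyl}oxolan-3-yl]methanol
Conditions: NaBH4, THF/MeOH, 0 °C
Reagents that add atoms: none
Why: Chemoselective 1,2-reduction of the aldehyde by borohydride should outrun enolisation and β-elimination, which locks C3 and leaves the alkene and the benzyl ethers untouched.

Step 7
Reactants: 11 [(2S,3R,4R)-2-[4-(benzyloxy)-3-methoxyphenyl]-4-{1-[4-(benzyloxy)-3,5-dimethoxyphenyl]ethenyl}oxolan-3-yl]methanol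
Product: 13 [4-(benzyloxy)-3,5-dimethoxyphenyl][(3S,4R,5S)-5-[4-(benzyloxy)-3-methoxyphenyl]-4-(hydroxymethyl)oxolan-3-yl]methanone (route locants 2S,3R,4S), via vicinal diol 12 (not isolated)
Conditions: OsO4 (2 mol %), NaIO4, 2,6-lutidine, 1,4-dioxane/H2O, rt
Reagents that add atoms: sodium periodate, [Na+].[O-]I(=O)(=O)=O (oxygen passed on through catalytic OsO4); water, O
Why: In this Lemieux–Johnson oxidation the only C=C bond is dihydroxylated and the tertiary/primary glycol is cleaved in situ to the aryl ketone under near-neutral buffering, while C4, now enolisable, already holds the thermodynamically preferred trans arrangement and the trans hydroxy ketone cannot close to a strained hemiketal.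

Step 8
Reactants: 13 [4-(benzyloxy)-3,5-dimethoxyphenyl][(3S,4R,5S)-5-[4-(benzyloxy)-3-methoxyphenyl]-4-(hydroxymethyl)oxolan-3-yl]methanone
Product: 14 (4-hydroxy-3,5-dimethoxyphenyl)[(3S,4R,5S)-5-(4-hydroxy-3-methoxyphenyl)-4-(hydroxymethyl)oxolan-3-yl]methanone (target, route locants 2S,3R,4S)
Conditions: H2 (1 atm), 10% Pd/C, EtOAc/EtOH, rt, stopped after uptake of two equivalents
Reagents that add atoms: none
Why: Catalytic hydrogenolysis should cleave the two aryl benzyl ethers faster than it attacks the cyclic benzylic C2–O1 bond or the electron-rich aryl ketone, and it touches no stereocentre.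

Compound list
1 | 4-(benzyloxy)-3-methoxybenzaldehyde | COc1cc(C=O)ccc1OCc1ccccc1 | starting material
2 | (Z)-but-2-ene-1,4-diol | OC/C=C\CO | starting material
3 | 2-[4-(benzyloxy)-3-methoxyphenyl]-4,7-dihydro-1,3-dioxepine | COc1cc(C2OCC=CCO2)ccc1OCc1ccccc1 | intermediate
4 | 1-(4-hydroxy-3,5-dimethoxyphenyl)ethan-1-one | CC(=O)c1cc(OC)c(O)c(OC)c1 | starting material
5 | 1-[4-(benzyloxy)-3,5-dimethoxyphenyl]ethan-1-one | CC(=O)c1cc(OC)c(OCc2ccccc2)c(OC)c1 | intermediate
6 | potassium 1-[4-(benzyloxy)-3,5-dimethoxyphenyl]ethen-1-olate (not isolated) | [K+].[O-]C(=C)c1cc(OC)c(OCc2ccccc2)c(OC)c1 | intermediate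
7 | 1-[4-(benzyloxy)-3,5-dimethoxyphenyl]ethenyl trifluoromethanesulfonate | C=C(OS(=O)(=O)C(F)(F)F)c1cc(OC)c(OCc2ccccc2)c(OC)c1 | intermediate
8 | (5R)-2-[4-(benzyloxy)-3-methoxyphenyl]-5-{1-[4-(benzyloxy)-3,5-dimethoxyphenyl]ethenyl}-4,5-dihydro-1,3-dioxepine (C2d epimers) | COc1cc(C2OC[C@@H](C(=C)c3cc(OC)c(OCc4ccccc4)c(OC)c3)C=CO2)ccc1OCc1ccccc1 | intermediate
9 | (E)-oxocarbenium triflate of 1 O-linked through CH2 to the (R)-allylic carbon that bears the arylvinyl group and the (Z)-trimethylsilyl enol ether (not isolated) | COc1cc(/C=[O+]/C[C@@H](C(=C)c2cc(OC)c(OCc3ccccc3)c(OC)c2)/C=C\O[Si](C)(C)C)ccc1OCc1ccccc1.[O-]S(=O)(=O)C(F)(F)F | intermediate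
10 | (2S,3S,4R)-2-[4-(benzyloxy)-3-methoxyphenyl]-4-{1-[4-(benzyloxy)-3,5-dimethoxyphenyl]ethenyl}oxolane-3-carbaldehyde | COc1cc([C@H]2OC[C@@H](C(=C)c3cc(OC)c(OCc4ccccc4)c(OC)c3)[C@@H]2C=O)ccc1OCc1ccccc1 | intermediate
11 | [(2S,3R,4R)-2-[4-(benzyloxy)-3-methoxyphenyl]-4-{1-[4-(benzyloxy)-3,5-dimethoxyphenyl]ethenyl}oxolan-3-yl]methanol | COc1cc([C@H]2OC[C@@H](C(=C)c3cc(OC)c(OCc4ccccc4)c(OC)c3)[C@@H]2CO)ccc1OCc1ccccc1 | intermediate
12 | 1-[4-(benzyloxy)-3,5-dimethoxyphenyl]-1-[(3S,4R,5S)-5-[4-(benzyloxy)-3-methoxyphenyl]-4-(hydroxymethyl)oxolan-3-yl]ethane-1,2-diol (carbinol epimers, not isolated) | COc1cc([C@H]2OC[C@@H](C(O)(CO)c3cc(OC)c(OCc4ccccc4)c(OC)c3)[C@@H]2CO)ccc1OCc1ccccc1 | intermediate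
13 | [4-(benzyloxy)-3,5-dimethoxyphenyl][(3S,4R,5S)-5-[4-(benzyloxy)-3-methoxyphenyl]-4-(hydroxymethyl)oxolan-3-yl]methanone | COc1cc([C@H]2OC[C@@H](C(=O)c3cc(OC)c(OCc4ccccc4)c(OC)c3)[C@@H]2CO)ccc1OCc1ccccc1 | intermediate
14 | (4-hydroxy-3,5-dimethoxyphenyl)[(3S,4R,5S)-5-(4-hydroxy-3-methoxyphenyl)-4-(hydroxymethyl)oxolan-3-yl]methanone | COc1cc([C@H]2OC[C@@H](C(=O)c3cc(OC)c(O)c(OC)c3)[C@@H]2CO)ccc1O | target

Total step count: 8. Longest linear sequence: 7 (steps 2–8, from acetosyringone).

Steps most likely to fail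

**Step 4.**
- Risks: slow carbopalladation by the hindered α-arylvinylpalladium species; palladium-hydride-mediated migration of either double bond; insufficient discrimination of the enantiotopic alkene carbons.
- The fallback sets out from 7 (and uses 1 again) and comes back at 13.
- It replaces the Heck/ring-contraction pair by a conjugate addition and the classical lactone-aldol sequence.
- In that sequence the lactone β-centre relays C3 and is itself corrected at the end, so the (4S) lactone is required.
- Miyaura borylation of 7 (B2pin2, PdCl2(PPh3)2, PPh3, KOPh, toluene, 50 °C) should give the alkenyl boronate F1.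
- Hayashi–Miyaura 1,4-addition of F1 to furan-2(5H)-one (Rh(acac)(C2H4)2, (S)-BINAP, dioxane/H2O, sense assigned by analogy with cyclic enones) should give the (4S)-β-alkenyl butyrolactone F2.
- Aldol addition to 1 (LDA, THF, −78 °C) should occur anti to the β-substituent and give the trans aldol adduct F3, whose carbinol epimers are irrelevant.
- LiAlH4 should give the triol F4.
- Acid-catalysed cyclodehydration through the benzylic cation (CSA cat., CH2Cl2, 0 °C) should give the 2,3-trans-3,4-cis oxolane alcohol F5.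
- Lemieux–Johnson cleavage through the diol F6 should give the 3,4-cis ketone F7.
- DBU in CH2Cl2 should epimerise C4 of F7 to the trans ketone 13.

**Step 5.**
- Risks: capture of the oxocarbenium ion by the styrene-type double bond; acid-induced migration of that double bond through C4 with loss of the relay centre; incomplete equilibration at C2 and C3.
- The fallback sets out from 3 and 7 and comes back at 13.
- It exchanges the intramolecular O-to-C transfer for an intermolecular aldol and a separate etherification.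
- The Heck reaction is run with (R)-t-Bu-PHOX to give the (5S)-dioxepine F8.
- Mild aqueous acid (PPTS, wet THF) should hydrolyse the vinyl acetal to the (4S)-lactol F9 and return aldehyde 1.
- Oxidation (TEMPO, PhI(OAc)2, CH2Cl2) should give the lactone F2.
- From F2 the sequence F3, F4, F5, F6, F7 described above is followed to 13.

**Step 8.**
- Risks: over-reduction, namely hydrogenolysis of the cyclic benzylic C2–O1 bond or reduction of the aryl ketone.
- The fallback sets out from 13 and comes back at 14.
- Reductive cleavage is replaced by Lewis-acid debenzylation with a cation scavenger (BCl3, pentamethylbenzene, CH2Cl2, −78 °C).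
- Any transient opening at C2 should reclose to the same thermodynamic all-trans oxolane.
- It makes no new compound (entry F0).

Further compounds
F1 | step 4 | 2-{1-[4-(benzyloxy)-3,5-dimethoxyphenyl]ethenyl}-4,4,5,5-tetramethyl-1,3,2-dioxaborolane | C=C(B1OC(C)(C)C(C)(C)O1)c1cc(OC)c(OCc2ccccc2)c(OC)c1
F2 | step 4 | (4S)-4-{1-[4-(benzyloxy)-3,5-dimethoxyphenyl]ethenyl}oxolan-2-one | O=C1OC[C@H](C(=C)c2cc(OC)c(OCc3ccccc3)c(OC)c2)C1
F3 | step 4 | (3S,4S)-3-{[4-(benzyloxy)-3-methoxyphenyl](hydroxy)methyl}-4-{1-[4-(benzyloxy)-3,5-dimethoxyphenyl]ethenyl}oxolan-2-one (carbinol epimers) | O=C1OC[C@H](C(=C)c2cc(OC)c(OCc3ccccc3)c(OC)c2)[C@H]1C(O)c1ccc(OCc2ccccc2)c(OC)c1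
F4 | step 4 | (2R,3S)-2-{[4-(benzyloxy)-3-methoxyphenyl](hydroxy)methyl}-3-{1-[4-(benzyloxy)-3,5-dimethoxyphenyl]ethenyl}butane-1,4-diol (carbinol epimers) | OC[C@H](C(=C)c1cc(OC)c(OCc2ccccc2)c(OC)c1)[C@H](CO)C(O)c1ccc(OCc2ccccc2)c(OC)c1
F5 | step 4 | [(2S,3R,4S)-2-[4-(benzyloxy)-3-methoxyphenyl]-4-{1-[4-(benzyloxy)-3,5-dimethoxyphenyl]ethenyl}oxolan-3-yl]methanol | COc1cc([C@H]2OC[C@H](C(=C)c3cc(OC)c(OCc4ccccc4)c(OC)c3)[C@@H]2CO)ccc1OCc1ccccc1
F6 | step 4 | 1-[4-(benzyloxy)-3,5-dimethoxyphenyl]-1-[(3R,4R,5S)-5-[4-(benzyloxy)-3-methoxyphenyl]-4-(hydroxymethyl)oxolan-3-yl]ethane-1,2-diol (carbinol epimers) | COc1cc([C@H]2OC[C@H](C(O)(CO)c3cc(OC)c(OCc4ccccc4)c(OC)c3)[C@@H]2CO)ccc1OCc1ccccc1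
F7 | step 4 | [4-(benzyloxy)-3,5-dimethoxyphenyl][(3R,4R,5S)-5-[4-(benzyloxy)-3-methoxyphenyl]-4-(hydroxymethyl)oxolan-3-yl]methanone | COc1cc([C@H]2OC[C@H](C(=O)c3cc(OC)c(OCc4ccccc4)c(OC)c3)[C@@H]2CO)ccc1OCc1ccccc1
F8 | step 5 | (5S)-2-[4-(benzyloxy)-3-methoxyphenyl]-5-{1-[4-(benzyloxy)-3,5-dimethoxyphenyl]ethenyl}-4,5-dihydro-1,3-dioxepine (C2d epimers) | COc1cc(C2OC[C@H](C(=C)c3cc(OC)c(OCc4ccccc4)c(OC)c3)C=CO2)ccc1OCc1ccccc1
F9 | step 5 | (4S)-4-{1-[4-(benzyloxy)-3,5-dimethoxyphenyl]ethenyl}oxolan-2-ol (anomers) | OC1OC[C@H](C(=C)c2cc(OC)c(OCc3ccccc3)c(OC)c2)C1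
F0 | step 8 | none | none
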